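**Assumption:** the SMILES is read as the (R)-terpinen-4-yl ester of 4-hydroxy-3,5-diprenylbenzoic acid (R at the ring carbinol carbon); (S)-2-hydroxy-3-methylbutanoic acid is bought (it is also one step from L-valine).

## Retrosynthetic overview

1. Ester C–O bond: target ⇒ lithium alkoxide of (R)-terpinen-4-ol 15 + O-TBS-protected aroyl chloride 22; the phenol TBS group is removed last.
2. 15 ⇒ enol triflate 13 (methyl cross-coupling) ⇒ enone 11 by regiospecific conjugate reduction and enolate trapping; the enone C=C keeps the two ring arms distinct.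
3. Cyclohexenone ring (the only ring made, closed once by intramolecular aldol condensation) ⇒ keto-aldehyde 8 ⇒ Michael adduct 6.
4. Key C–C bond: intermolecular Michael addition of the Seebach dioxolanone enolate of (S)-2-hydroxy-3-methylbutanoic acid to methyl vinyl ketone, anti to tert-butyl; this sets the quaternary carbinol centre.
5. Acid part ⇒ CO2 + aryllithium from 4-bromo-2,6-diprenylphenol ⇒ 4-bromophenol + prenyl bromide.

## Route

**Step 1**
Reactants: 1 (S)-2-hydroxy-3-methylbutanoic acid; 2 pivalaldehyde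
Product: 3 (2S,5S)-2-tert-butyl-5-isopropyl-1,3-dioxolan-4-one (cis)
Conditions: cat. TsOH·H2O, cat. H2SO4, pentane, reflux, Dean–Stark; cis isomer purified by chromatography or low-temperature crystallisation
Reagents that add atoms: none
Why: Acid-catalysed acetalisation (Seebach self-regeneration-of-stereocentres template) gives mainly the cis acetal (about 95:5), so the acetal centre is set relative to the existing (S) centre.

**Step 2**
Reactants: 3 (2S,5S)-2-tert-butyl-5-isopropyl-1,3-dioxolan-4-one; 4 methyl vinyl ketone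
Product: 6 (2S,5S)-2-tert-butyl-5-isopropyl-5-(3-oxobutyl)-1,3-dioxolan-4-one, via lithium dioxolanone enolate 5 (not isolated)
Conditions: LDA (commercial, 1.05 eq), THF/DMPU, −78 °C; then 4 (1.2 eq, slow addition), −78 °C; AcOH quench at −78 °C
Reagents that add atoms: none
Why: Intermolecular Michael addition in which the planar enolate is attacked anti to the tert-butyl group, so the new C–C bond replaces the former C–H and fixes the quaternary carbinol centre (expected dr ≥ 95:5, minor isomer removed by chromatography).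

**Step 3**
Reactants: 6 (2S,5S)-2-tert-butyl-5-isopropyl-5-(3-oxobutyl)-1,3-dioxolan-4-one
Product: 7 (2S)-2-isopropylhexane-1,2,5-triol (mixture of C5 epimers)
Conditions: LiAlH4, THF, 0 °C → reflux; Fieser work-up
Reagents that add atoms: none
Why: Hydride reduction of the lactone-acetal and the ketone releases the auxiliary and gives the triol without touching the quaternary centre; the C5 epimers converge in the next step.

**Step 4**
Reactants: 7 (2S)-2-isopropylhexane-1,2,5-triol
Product: 8 (2S)-2-hydroxy-2-isopropyl-5-oxohexanal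
Conditions: (COCl)2, DMSO, CH2Cl2, −78 °C; Et3N, −78 → 0 °C; used crude
Reagents that add atoms: none
Why: Swern oxidation converts the primary and secondary alcohols to aldehyde and ketone, while the tertiary alcohol cannot be oxidised and the non-enolisable aldehyde cannot epimerise.

**Step 5**
Reactants: 8 (2S)-2-hydroxy-2-isopropyl-5-oxohexanal
Product: 10 (4S)-4-hydroxy-4-isopropylcyclohex-2-en-1-one, via aldol adduct 9 (not isolated)
Conditions: KOH (0.5 eq), MeOH, 0 °C → rt (40 °C to complete dehydration)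
Reagents that add atoms: none
Why: Intramolecular aldol condensation (second half of a Robinson annulation) can only close the six-membered ring from the methyl-ketone enolate onto the non-enolisable aldehyde, and E1cB dehydration gives the enone.

**Step 6**
Reactants: 10 (4S)-4-hydroxy-4-isopropylcyclohex-2-en-1-one
Product: 11 (4S)-4-isopropyl-4-(triethylsilyloxy)cyclohex-2-en-1-one
Conditions: TESOTf, 2,6-lutidine, CH2Cl2, −78 → 0 °C
Reagents that add atoms: triethylsilyl trifluoromethanesulfonate, CC[Si](CC)(CC)OS(=O)(=O)C(F)(F)F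
Why: Silyl triflate protection of the hindered tertiary alcohol prevents alkoxide formation and O-triflation in the next step.

**Step 7**
Reactants: 11 (4S)-4-isopropyl-4-(triethylsilyloxy)cyclohex-2-en-1-one
Product: 13 (4R)-4-isopropyl-4-(triethylsilyloxy)cyclohex-1-en-1-yl trifluoromethanesulfonate, via lithium enolate 12 (not isolated)
Conditions: L-Selectride (1.05 eq), THF, −78 °C; then PhNTf2, −78 → 0 °C; sat. NH4Cl
Reagents that add atoms: N-phenylbis(trifluoromethanesulfonimide), O=S(=O)(N(c1ccccc1)S(=O)(=O)C(F)(F)F)C(F)(F)F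
Why: Conjugate (1,4) reduction of a β-unsubstituted cyclohexenone gives the C1=C2 enolate regiospecifically, and trapping it under strictly aprotic conditions (no enolate equilibration through the achiral saturated ketone) carries the chirality of the enone into the triflate.

**Step 8**
Reactants: 13 (4R)-4-isopropyl-4-(triethylsilyloxy)cyclohex-1-en-1-yl trifluoromethanesulfonate
Product: 14 triethyl{[(1R)-1-isopropyl-4-methylcyclohex-3-en-1-yl]oxy}silane
Conditions: MeMgBr, Fe(acac)3 (5 mol%), THF/NMP, −30 → 0 °C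
Reagents that add atoms: methylmagnesium bromide, C[Mg]Br
Why: Iron-catalysed Kumada-type cross-coupling of the alkenyl triflate installs the ring methyl without moving the double bond.

**Step 9**
Reactants: 14 triethyl{[(1R)-1-isopropyl-4-methylcyclohex-3-en-1-yl]oxy}silane
Product: 15 (R)-terpinen-4-ol [(1R)-4-methyl-1-(propan-2-yl)cyclohex-3-en-1-ol]
Conditions: TBAF, THF, rt → 40 °C (ee checked by chiral GC)
Reagents that add atoms: none
Why: Fluoride desilylation frees the tertiary alcohol under non-acidic conditions, avoiding dehydration to terpinenes.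

**Step 10**
Reactants: 16 4-bromophenol; 17 prenyl bromide (2.5 eq)
Product: 18 4-bromo-2,6-bis(3-methylbut-2-en-1-yl)phenol
Conditions: aq. KOH (2.5 eq), H2O, rt, vigorous stirring; chromatography (expected 30–40%)
Reagents that add atoms: none
Why: C-alkylation of a phenoxide in water (oxygen shielded by hydrogen bonding) gives ortho,ortho'-diprenylation with SN2 attack at the primary carbon of the allylic bromide; the para position is blocked by bromine.

**Step 11**
Reactants: 18 4-bromo-2,6-bis(3-methylbut-2-en-1-yl)phenol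
Product: 19 [4-bromo-2,6-bis(3-methylbut-2-en-1-yl)phenoxy](tert-butyl)dimethylsilane
Conditions: TBSOTf, 2,6-lutidine, CH2Cl2, 0 °C → rt
Reagents that add atoms: tert-butyldimethylsilyl trifluoromethanesulfonate, CC(C)(C)[Si](C)(C)OS(=O)(=O)C(F)(F)F
Why: Silyl triflate protects the hindered 2,6-disubstituted phenol as an ether that survives organolithiums and is later removed by fluoride.

**Step 12**
Reactants: 19 [4-bromo-2,6-bis(3-methylbut-2-en-1-yl)phenoxy](tert-butyl)dimethylsilane
Product: 21 4-(tert-butyldimethylsilyloxy)-3,5-bis(3-methylbut-2-en-1-yl)benzoic acid, via aryllithium 20 (not isolated)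
Conditions: t-BuLi (2.1 eq), THF, −78 °C; CO2 (g), −78 → 0 °C; 1 M HCl to pH 3–4 at 0 °C
Reagents that add atoms: carbon dioxide, O=C=O
Why: Bromine–lithium exchange is much faster than allylic/benzylic deprotonation at −78 °C, and carboxylation of the aryllithium gives the benzoic acid.

**Step 13**
Reactants: 21 4-(tert-butyldimethylsilyloxy)-3,5-bis(3-methylbut-2-en-1-yl)benzoic acid
Product: 22 4-(tert-butyldimethylsilyloxy)-3,5-bis(3-methylbut-2-en-1-yl)benzoyl chloride
Conditions: Ghosez reagent (1.2 eq), CH2Cl2, 0 °C → rt; concentrated and used crude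
Reagents that add atoms: 1-chloro-N,N,2-trimethylprop-1-en-1-amine (Ghosez reagent), CC(C)=C(Cl)N(C)C
Why: Neutral, HCl-free acid chloride formation protects the acid-sensitive prenyl groups and the silyl ether.

**Step 14**
Reactants: 15 (R)-terpinen-4-ol; 22 4-(tert-butyldimethylsilyloxy)-3,5-bis(3-methylbut-2-en-1-yl)benzoyl chloride
Product: 24 (1R)-1-isopropyl-4-methylcyclohex-3-en-1-yl 4-(tert-butyldimethylsilyloxy)-3,5-bis(3-methylbut-2-en-1-yl)benzoate, via lithium alkoxide 23 (not isolated)
Conditions: 15, n-BuLi (1.05 eq), THF, −78 → 0 °C; then 22, 0 °C → rt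
Reagents that add atoms: none
Why: O-acylation of a pre-formed tertiary lithium alkoxide with an unhindered aroyl chloride is the dependable way to esterify a hindered tertiary alcohol, and the C–O bond at the stereocentre is not broken.

**Step 15**
Reactants: 24 (1R)-1-isopropyl-4-methylcyclohex-3-en-1-yl 4-(tert-butyldimethylsilyloxy)-3,5-bis(3-methylbut-2-en-1-yl)benzoate
Product: 25 (1R)-1-isopropyl-4-methylcyclohex-3-en-1-yl 4-hydroxy-3,5-bis(3-methylbut-2-en-1-yl)benzoate (target)
Conditions: TBAF (1.1 eq), THF, 0 °C; aqueous work-up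
Reagents that add atoms: none
Why: Fluoride cleavage of the aryl silyl ether is fast and leaves the hindered tertiary ester and all three trisubstituted alkenes untouched.

## Compound list

1 | (S)-2-hydroxy-3-methylbutanoic acid | CC(C)[C@H](O)C(=O)O | starting material
2 | pivalaldehyde (2,2-dimethylpropanal) | CC(C)(C)C=O | starting material
3 | (2S,5S)-2-tert-butyl-5-isopropyl-1,3-dioxolan-4-one | CC(C)[C@@H]1O[C@H](C(C)(C)C)OC1=O | intermediate
4 | methyl vinyl ketone (but-3-en-2-one) | C=CC(C)=O | starting material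
5 | lithium (2S)-2-tert-butyl-5-isopropyl-1,3-dioxol-4-olate (formed in situ) | CC(C)C1=C([O-])O[C@@H](C(C)(C)C)O1.[Li+] | intermediate
6 | (2S,5S)-2-tert-butyl-5-isopropyl-5-(3-oxobutyl)-1,3-dioxolan-4-one | CC(C)[C@]1(CCC(C)=O)O[C@H](C(C)(C)C)OC1=O | intermediate
7 | (2S)-2-isopropylhexane-1,2,5-triol (C5 epimers) | CC(C)[C@](CO)(CCC(C)O)O | intermediate
8 | (2S)-2-hydroxy-2-isopropyl-5-oxohexanal | CC(C)[C@](C=O)(CCC(C)=O)O | intermediate
9 | (4S)-3,4-dihydroxy-4-isopropylcyclohexan-1-one (C3 epimers, formed in situ) | CC(C)[C@]1(O)C(O)CC(=O)CC1 | intermediate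
10 | (4S)-4-hydroxy-4-isopropylcyclohex-2-en-1-one | CC(C)[C@]1(O)C=CC(=O)CC1 | intermediate
11 | (4S)-4-isopropyl-4-(triethylsilyloxy)cyclohex-2-en-1-one | CC(C)[C@]1(O[Si](CC)(CC)CC)C=CC(=O)CC1 | intermediate
12 | lithium (4R)-4-isopropyl-4-(triethylsilyloxy)cyclohex-1-en-1-olate (formed in situ) | CC(C)[C@]1(O[Si](CC)(CC)CC)CC=C([O-])CC1.[Li+] | intermediate
13 | (4R)-4-isopropyl-4-(triethylsilyloxy)cyclohex-1-en-1-yl trifluoromethanesulfonate | CC(C)[C@]1(O[Si](CC)(CC)CC)CC=C(OS(=O)(=O)C(F)(F)F)CC1 | intermediate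
14 | triethyl{[(1R)-1-isopropyl-4-methylcyclohex-3-en-1-yl]oxy}silane | CC(C)[C@]1(O[Si](CC)(CC)CC)CC=C(C)CC1 | intermediate
15 | (R)-terpinen-4-ol, (1R)-4-methyl-1-(propan-2-yl)cyclohex-3-en-1-ol | CC(C)[C@]1(O)CC=C(C)CC1 | intermediate
16 | 4-bromophenol | Oc1ccc(Br)cc1 | starting material
17 | prenyl bromide (1-bromo-3-methylbut-2-ene) | CC(C)=CCBr | starting material
18 | 4-bromo-2,6-bis(3-methylbut-2-en-1-yl)phenol | CC(C)=CCc1cc(Br)cc(CC=C(C)C)c1O | intermediate
19 | [4-bromo-2,6-bis(3-methylbut-2-en-1-yl)phenoxy](tert-butyl)dimethylsilane | CC(C)=CCc1cc(Br)cc(CC=C(C)C)c1O[Si](C)(C)C(C)(C)C | intermediate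
20 | {4-(tert-butyldimethylsilyloxy)-3,5-bis(3-methylbut-2-en-1-yl)phenyl}lithium (formed in situ) | [Li]c1cc(CC=C(C)C)c(O[Si](C)(C)C(C)(C)C)c(CC=C(C)C)c1 | intermediate
21 | 4-(tert-butyldimethylsilyloxy)-3,5-bis(3-methylbut-2-en-1-yl)benzoic acid | CC(C)=CCc1cc(C(=O)O)cc(CC=C(C)C)c1O[Si](C)(C)C(C)(C)C | intermediate
22 | 4-(tert-butyldimethylsilyloxy)-3,5-bis(3-methylbut-2-en-1-yl)benzoyl chloride | CC(C)=CCc1cc(C(=O)Cl)cc(CC=C(C)C)c1O[Si](C)(C)C(C)(C)C | intermediate
23 | lithium (1R)-4-methyl-1-(propan-2-yl)cyclohex-3-en-1-olate (formed in situ) | CC(C)[C@]1([O-])CC=C(C)CC1.[Li+] | intermediate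
24 | (1R)-1-isopropyl-4-methylcyclohex-3-en-1-yl 4-(tert-butyldimethylsilyloxy)-3,5-bis(3-methylbut-2-en-1-yl)benzoate | CC(C)=CCc1cc(C(=O)O[C@@]2(C(C)C)CC=C(C)CC2)cc(CC=C(C)C)c1O[Si](C)(C)C(C)(C)C | intermediate
25 | (1R)-1-isopropyl-4-methylcyclohex-3-en-1-yl 4-hydroxy-3,5-bis(3-methylbut-2-en-1-yl)benzoate | CC(C)=CCc1cc(C(=O)O[C@@]2(C(C)C)CC=C(C)CC2)cc(CC=C(C)C)c1O | target

## Summary

Total steps: 15. Longest linear sequence: 11 steps (steps 1–9, 14, 15); the aryl branch (steps 10–13) joins at step 14.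

**Steps most likely to fail**

Step 2 (MVK may polymerise or add 1,2 before the short-lived enolate is consumed). The fallback sets out from 3 and comes back at 6. Enolate 5 (LDA, THF/DMPU, −78 °C) is alkylated, again anti to the tert-butyl group, with 3-chloro-1-iodobut-2-ene, made beforehand from commercial 1,3-dichlorobut-2-ene and NaI in acetone (Wichterle reagent). This gives (2S,5S)-2-tert-butyl-5-(3-chlorobut-2-en-1-yl)-5-isopropyl-1,3-dioxolan-4-one F1. Hydrolysis of the vinyl chloride (Hg(OAc)2, HCO2H, rt) then gives methyl ketone 6.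

Step 7 (1,2-reduction next to the quaternary centre, or enolate equilibration that would erode ee). The fallback sets out from 11 and comes back at 13. Enone 11 is 1,4-hydrosilylated (Et3SiH, 1 mol% RhCl(PPh3)3, benzene, 50 °C) to the isolable silyl enol ether (4R)-4-isopropyl-1,4-bis(triethylsilyloxy)cyclohex-1-ene F2. MeLi (THF, 0 °C) cleaves only the enol silyl group and regenerates enolate 12 regiospecifically, and PhNTf2 gives 13.

Step 10 (mono-, O- and over-alkylated by-products, low yield). The fallback sets out from 16 and comes back at 18, building each prenyl group by aromatic Claisen rearrangement. 16 is O-alkylated with 3-chloro-3-methylbut-1-yne (cat. CuCl2, DBU, MeCN, 0 °C) to 1-bromo-4-[(2-methylbut-3-yn-2-yl)oxy]benzene F3. Lindlar semi-hydrogenation (H2, quinoline, EtOAc) gives 1-bromo-4-[(2-methylbut-3-en-2-yl)oxy]benzene F4. Heating (PhNEt2, 150–180 °C) gives 4-bromo-2-(3-methylbut-2-en-1-yl)phenol F5. The same three operations are repeated: O-alkylation to 4-bromo-1-[(2-methylbut-3-yn-2-yl)oxy]-2-(3-methylbut-2-en-1-yl)benzene F6, semi-hydrogenation to 4-bromo-1-[(2-methylbut-3-en-2-yl)oxy]-2-(3-methylbut-2-en-1-yl)benzene F7, and Claisen rearrangement into the remaining ortho position to give 18.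

## Further compounds

F1 | step 2 | (2S,5S)-2-tert-butyl-5-(3-chlorobut-2-en-1-yl)-5-isopropyl-1,3-dioxolan-4-one | CC(C)[C@]1(CC=C(C)Cl)O[C@H](C(C)(C)C)OC1=O
F2 | step 7 | (4R)-4-isopropyl-1,4-bis(triethylsilyloxy)cyclohex-1-ene | CC(C)[C@]1(O[Si](CC)(CC)CC)CC=C(O[Si](CC)(CC)CC)CC1
F3 | step 10 | 1-bromo-4-[(2-methylbut-3-yn-2-yl)oxy]benzene | C#CC(C)(C)Oc1ccc(Br)cc1
F4 | step 10 | 1-bromo-4-[(2-methylbut-3-en-2-yl)oxy]benzene | C=CC(C)(C)Oc1ccc(Br)cc1
F5 | step 10 | 4-bromo-2-(3-methylbut-2-en-1-yl)phenol | CC(C)=CCc1cc(Br)ccc1O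
F6 | step 10 | 4-bromo-1-[(2-methylbut-3-yn-2-yl)oxy]-2-(3-methylbut-2-en-1-yl)benzene | C#CC(C)(C)Oc1ccc(Br)cc1CC=C(C)C
F7 | step 10 | 4-bromo-1-[(2-methylbut-3-en-2-yl)oxy]-2-(3-methylbut-2-en-1-yl)benzene | C=CC(C)(C)Oc1ccc(Br)cc1CC=C(C)C
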